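In this scheme, a D charged stands at any moment as D, L, J or L.G, so what J takes, L.G can't have.

    D → L (k1 = 0.0028 s⁻¹)
    X → G (k2 = 0.010 s⁻¹)
    L + G → L.G (k3 = 1.6 M⁻¹ s⁻¹)
    L → J (k4 = 6.8 × 10⁻⁴ s⁻¹)
    X + Z → X.Z (k5 = 0.53 M⁻¹ s⁻¹)

in all of them: Z 6.50 mM; time 30 min
- Thursday's: D 0.13 M (fed, over 25 min); X 0.130 M; all else is in the flask from the start; the feed brings no volume worth counting
- Sunday's: D 0.13 M; X 0.130 M (fed, over 25 min); all else is in the flask from the start; the feed brings no volume worth counting
- Tuesday's: D 0.13 M; X 0.130 M (in portions, 3, over 25 min); first portion at the start, last at 25 min
- Monday's: D 0.13 M; X 0.130 M; everything together at the start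

* the flask that comes out highest in amount of L.G, in percent of the D charged, or "all alike" when all lie within 1.5 percentage points (Thursday's / Sunday's / Tuesday's / Monday's / all alike)
* L.G at the end, in percent of the D charged, Thursday's
* L.G at the end, in percent of the D charged, Sunday's
* L.G at the end, in percent of the D charged, Tuesday's
* L.G at the end, in percent of the D charged, Monday's

L is the species that waits for G, and it lasts 24.5 min on average against step 4. So count the lifetimes of L in the time tf over which X comes in, n = k4·tf, the wait number: 1.02. The charges of D and X are equal, which keeps this count simple.

Here is my reckoning, from two extremes. In the first, G stands ready before L appears, so L is caught at once. Then G from X is the limiting reagent. Take off the X that Z consumes, and L.G comes to 95.0%. That is my figure for Monday's, because X halves in 1.2 min, faster than D's 4.1 min. Thursday's also has G waiting, but its fed D is still turning over at the end, which gives me 89.9%.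

In the second extreme, all the L stands there at the start and X trickles in. L then drains by step 4 and by the feed of X together, and in this reckoning it reaches zero after 17.2 min. The feed has caught 68.9% by then, leaving Z aside, and I take that as a rough floor for Sunday's. Sunday's L arrives over D's lifetime of 5.95 min, shorter than the feed, so it should lie above that floor but nearer to it than to the first extreme. Tuesday's spreads X over the same tf, so I place it beside Sunday's. That gives Monday's.

The forecast named Monday's, with 87% for Thursday's, 75% for Sunday's, 76% for Tuesday's and 94.4% for Monday's. Its ground was this: “L is lost to J only while it sits waiting for G”. Its Sunday's figure is a value, where mine is a rough floor, and my Thursday's stands higher than its figure.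

The simulation gives 87.4% for Thursday's, 75.2% for Sunday's, 74.7% for Tuesday's and 94.9% for Monday's, so Monday's comes highest and the forecast held. Sunday's J reads 24.1%, below the 31.1% that n = 1.02 gives at the floor. Tuesday's has the same n, and its J reads 24.5%, against 0.832% in Thursday's, where X stands in the flask from the start. The largest single effect on the gap between Monday's and Tuesday's is the conversion of L into J: the gap is 20 percentage points with that step and 3.2 points without it.

The constants used here are made up, and the outcome is calculated.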